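**Plan**

- Locants: C1 lactone C=O, C2 H2, C3 H–O(peroxide), C4 (Me)–O(lactone), C5 H2, C6 (Me)(aryl-C9 chain)–O(peroxide). The retrosynthesis cuts C5–C6 and O–C4 in one operation, then O–C3, then the chain bonds.
- Enabling feature: C5H2 of the 1,2-dioxane lies between two fully substituted, oxygen-bearing carbons. C6 can be raised to a peroxycarbenium ion (ketal level). C4 can be a tertiary cation that the C1 carboxyl, held on C3, closes into the γ-lactone; C4=C5 is then an isopropenyl group.
- Forward: the aryl-C9 chain is built into a 2-methyl-1-alkene and ozonized in methanol to the α-methoxy hydroperoxide (C6 with its O–O). This adds enantioselectively to 4-methylpenta-2,4-dienal (O–C3), and the aldehyde is oxidized to the acid. One Lewis-acid cascade then closes the 1,2-dioxane and the lactone, and desilylation ends the route.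
- Stereochemistry: C3 comes from the aminocatalyst, C4 from the cis ring fusion imposed by the short tether, and C6 from the chair transition state of the ring closure; C4 and C6 are both relayed from C3.
- Helpers: the ketal OMe on C6 (leaving group), a transient trimethylsilyl ester and the TBS ether on the phenol; all are removed in or after the key step.

Key step: step 7

Remark: compounds 7, 11, 12 and 13 are used as mixtures of epimers at the peroxyketal carbon, which becomes planar in step 7; the locants C1–C6 defined above are used throughout.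

**Route**

Step 1
Reactants: 1 (4-bromophenoxy)(tert-butyl)dimethylsilane; 2 1,9-dibromononane
Product: 4 [4-(9-bromononyl)phenoxy](tert-butyl)dimethylsilane, via arylmagnesium bromide 3 (not isolated)
Conditions: Mg, THF, 50 °C; then added to the dibromide (threefold excess, surplus recovered by distillation), Li2CuCl4 (3 mol%), THF, −10 °C to rt
Reagents that add atoms: none
Why: Copper-catalysed coupling of an aryl Grignard reagent with a primary alkyl bromide; the excess of dibromide should limit double arylation, and the aryl silyl ether is inert to Mg and to the cuprate.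

Step 2
Reactants: 4 [4-(9-bromononyl)phenoxy](tert-butyl)dimethylsilane; 5 isopropenylmagnesium bromide (prop-1-en-2-ylmagnesium bromide)
Product: 6 tert-butyldimethyl[4-(10-methylundec-10-en-1-yl)phenoxy]silane
Conditions: Fe(acac)3 (5 mol%), TMEDA, hexamethylenetetramine, THF, 0 °C
Reagents that add atoms: none
Why: Iron-catalysed cross-coupling of a primary alkyl bromide with an alkenyl Grignard reagent joins the sp3 and sp2 carbons without isomerizing the 1,1-disubstituted alkene.

Step 3
Reactants: 6 tert-butyldimethyl[4-(10-methylundec-10-en-1-yl)phenoxy]silane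
Product: 7 rac-tert-butyl[4-(10-hydroperoxy-10-methoxyundecyl)phenoxy]dimethylsilane
Conditions: O3, CH2Cl2/MeOH 4:1, −78 °C (Sudan red 7B end point), N2 purge, no reductant
Reagents that add atoms: ozone ([O-][O+]=O); methanol (CO)
Why: Ozonolysis in methanol (Criegee mechanism): the primary ozonide of a 1,1-dialkyl alkene should fragment mainly to the dialkyl carbonyl oxide and formaldehyde, and methanol traps the carbonyl oxide as the α-methoxy hydroperoxide; the alkene reacts far faster than the silyloxy arene.

Step 4
Reactants: 8 methacrolein (2-methylprop-2-enal); 9 (triphenylphosphoranylidene)acetaldehyde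
Product: 10 (2E)-4-methylpenta-2,4-dienal
Conditions: toluene, 80 °C, methacrolein in threefold excess, hydroquinone (trace); distillation
Reagents that add atoms: none
Why: Wittig reaction of the stabilized formyl ylide gives the (E)-enal, and the excess of methacrolein should prevent a second olefination.

Step 5
Reactants: 7 rac-tert-butyl[4-(10-hydroperoxy-10-methoxyundecyl)phenoxy]dimethylsilane; 10 (2E)-4-methylpenta-2,4-dienal
Product: 11 (3S)-3-({2-methoxy-11-[4-(tert-butyldimethylsilyloxy)phenyl]undecan-2-yl}peroxy)-4-methylpent-4-enal (both epimers at the ketal carbon)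
Conditions: (S)-2-{bis[3,5-bis(trifluoromethyl)phenyl](trimethylsilyloxy)methyl}pyrrolidine (10 mol%), toluene, 0 °C; the dienal in twofold amount, its unreacted surplus removed under vacuum; filtration through deactivated silica and immediate use
Reagents that add atoms: none
Why: Iminium-catalysed enantioselective oxa-Michael addition (asymmetric peroxidation of an enal with an α-alkoxyalkyl hydroperoxide), a 1:1 addition of O–H across C2=C3 in which every atom of both partners ends in 11: the aryl2(silyloxy)methyl group of the (S)-catalyst shields the Re face of C3 in the (E)-s-trans iminium ion, so the O–O nucleophile adds to the Si face and sets C3 as (S), and because C3 carries the larger LUMO coefficient, 1,4-addition should win over attack at the diene terminus.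

Step 6
Reactants: 11 (3S)-3-({2-methoxy-11-[4-(tert-butyldimethylsilyloxy)phenyl]undecan-2-yl}peroxy)-4-methylpent-4-enal
Product: 12 (3S)-3-({2-methoxy-11-[4-(tert-butyldimethylsilyloxy)phenyl]undecan-2-yl}peroxy)-4-methylpent-4-enoic acid
Conditions: NaClO2, NaH2PO4 (pH about 4–5), 2-methyl-2-butene, t-BuOH/H2O, 0 °C, short contact time; used without storage
Reagents that add atoms: sodium chlorite ([Na+].[O-]Cl=O)
Why: Pinnick oxidation converts the aldehyde into the acid under mildly acidic buffer without touching the peroxide, the ketal or C3, and 2-methyl-2-butene removes HOCl before it can chlorinate the isopropenyl group.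

Step 7
Reactants: 12 (3S)-3-({2-methoxy-11-[4-(tert-butyldimethylsilyloxy)phenyl]undecan-2-yl}peroxy)-4-methylpent-4-enoic acid
Product: 14 O-tert-butyldimethylsilyl-plakortolide F, via trimethylsilyl ester 13 (not isolated)
Conditions: BSA (1.5 equiv), CH2Cl2, 0 °C; then TMSOTf (0.2 equiv), −78 to −40 °C; Et3N quench
Reagents that add atoms: none
Why: Proposed new method: TMSOTf silylates the ketal methoxy group (far more basic than the peroxide oxygens) and loss of TMSOMe gives the C6 peroxycarbenium ion; the terminal carbon C5 of the isopropenyl group attacks it in a chair-like 6-endo-trig closure (C4=C5 and C6=O+ both inside the new 1,2-dioxane ring), and the tertiary C4 cation so formed is trapped by the carbonyl oxygen of the silyl ester on C3 in a five-membered closure (5-exo with respect to C4=C5), the silyl group leaving as TMSOTf so that the acid turns over. The closest known reaction types are the Lewis-acid-mediated 6-endo cyclization of unsaturated monoperoxyketals through peroxycarbenium ions with halide capture (4-halo-1,2-dioxanes) and carboxyl-terminated cation–olefin (Prins) cyclizations; their union in one peroxy-Prins/lactonization cascade is what is new. C4 is controlled by the tether: the short CH2CO2 arm on (3S)-C3 reaches the cation far more easily on its own face, so the γ-lactone should be cis-fused and C4 becomes (S). C6 is controlled by the chair transition state: the arm on C3 lies pseudoaxial to avoid A(1,2) strain with the C4 methyl group, and the long chain takes the site anti to O–O in the (E)-peroxycarbenium ion and therefore the equatorial position, which puts the chain cis to the arm, i.e. (6R). The step needs ionization of C–OMe and not of C–OO (secured by the methoxy leaving group and the oxophilic silyl acid), ring closure ahead of proton-initiated lactonization of the alkene (secured by excess BSA as proton trap and by the silyl ester), and the C6 facial preference, which rests only on the two conformational biases named and may be low because methyl and a primary alkyl chain differ little in size, the 6-epimer then being removed by chromatography.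

Step 8
Reactants: 14 O-tert-butyldimethylsilyl-plakortolide F
Product: 15 plakortolide F
Conditions: TBAF, AcOH (1:1), THF, 0 °C
Reagents that add atoms: none
Why: Fluoride cleaves the aryl silyl ether, and the acetic acid buffer keeps the medium non-basic so that the β-peroxy lactone cannot open by retro-oxa-Michael (E1cB) elimination or Kornblum–DeLaMare cleavage.

**Compound list**

1 | (4-bromophenoxy)(tert-butyl)dimethylsilane | CC(C)(C)[Si](C)(C)Oc1ccc(Br)cc1 | starting material
2 | 1,9-dibromononane | BrCCCCCCCCCBr | starting material
3 | {4-[(tert-butyldimethylsilyl)oxy]phenyl}magnesium bromide | CC(C)(C)[Si](C)(C)Oc1ccc([Mg]Br)cc1 | intermediate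
4 | [4-(9-bromononyl)phenoxy](tert-butyl)dimethylsilane | CC(C)(C)[Si](C)(C)Oc1ccc(CCCCCCCCCBr)cc1 | intermediate
5 | isopropenylmagnesium bromide (prop-1-en-2-ylmagnesium bromide) | CC(=C)[Mg]Br | starting material
6 | tert-butyldimethyl[4-(10-methylundec-10-en-1-yl)phenoxy]silane | CC(=C)CCCCCCCCCc1ccc(O[Si](C)(C)C(C)(C)C)cc1 | intermediate
7 | rac-tert-butyl[4-(10-hydroperoxy-10-methoxyundecyl)phenoxy]dimethylsilane | COC(C)(OO)CCCCCCCCCc1ccc(O[Si](C)(C)C(C)(C)C)cc1 | intermediate
8 | methacrolein (2-methylprop-2-enal) | CC(=C)C=O | starting material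
9 | (triphenylphosphoranylidene)acetaldehyde | O=CC=P(c1ccccc1)(c1ccccc1)c1ccccc1 | starting material
10 | (2E)-4-methylpenta-2,4-dienal | CC(=C)/C=C/C=O | intermediate
11 | (3S)-3-({2-methoxy-11-[4-(tert-butyldimethylsilyloxy)phenyl]undecan-2-yl}peroxy)-4-methylpent-4-enal, both ketal epimers | C=C(C)[C@H](CC=O)OOC(C)(OC)CCCCCCCCCc1ccc(O[Si](C)(C)C(C)(C)C)cc1 | intermediate
12 | (3S)-3-({2-methoxy-11-[4-(tert-butyldimethylsilyloxy)phenyl]undecan-2-yl}peroxy)-4-methylpent-4-enoic acid, both ketal epimers | C=C(C)[C@H](CC(=O)O)OOC(C)(OC)CCCCCCCCCc1ccc(O[Si](C)(C)C(C)(C)C)cc1 | intermediate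
13 | trimethylsilyl (3S)-3-({2-methoxy-11-[4-(tert-butyldimethylsilyloxy)phenyl]undecan-2-yl}peroxy)-4-methylpent-4-enoate | C=C(C)[C@H](CC(=O)O[Si](C)(C)C)OOC(C)(OC)CCCCCCCCCc1ccc(O[Si](C)(C)C(C)(C)C)cc1 | intermediate
14 | O-tert-butyldimethylsilyl-plakortolide F: (3R,4aS,7aS)-3-(9-{4-[(tert-butyldimethylsilyl)oxy]phenyl}nonyl)-3,4a-dimethyl-4,4a,7,7a-tetrahydrofuro[3,2-c][1,2]dioxin-6(3H)-one | C[C@@]1(CCCCCCCCCc2ccc(O[Si](C)(C)C(C)(C)C)cc2)C[C@]2(C)OC(=O)C[C@@H]2OO1 | intermediate
15 | plakortolide F: (3R,4aS,7aS)-3-[9-(4-hydroxyphenyl)nonyl]-3,4a-dimethyl-4,4a,7,7a-tetrahydrofuro[3,2-c][1,2]dioxin-6(3H)-one (cis-fused; 3S,4S,6R in the locants used above) | C[C@@]1(CCCCCCCCCc2ccc(O)cc2)C[C@]2(C)OC(=O)C[C@@H]2OO1 | target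

**Count**

Total steps: 8. Longest linear sequence: 7 steps (1 → 4 → 6 → 7 → 11 → 12 → 14 → 15); step 4 is the side branch.

**Steps most likely to fail**

1. Step 7 (proposed new method). What may go wrong: ionization may take the C–OO bond instead of C–OMe; the C4 cation may lose a proton or accept a hydride from C3 before the silyl ester closes; and the chair preference at C6 may be small, so that the 6-epimer is formed in a large share.
Fallback, known chemistry only, setting out from 6 and returning at 14: the C4–C5 bond and the C4 centre are made first and the peroxide ring is closed last by a peroxy-Michael addition. A copper bis(oxazoline)-catalysed carbonyl-ene reaction of 6 with methyl pyruvate (Cu(SbF6)2 with (S,S)-tert-butyl-bis(oxazoline), CH2Cl2; alkene delivered to the Si face of the chelated ketone) should give methyl (2S)-2-hydroxy-2-methyl-4-methylidene-13-[4-(tert-butyldimethylsilyloxy)phenyl]tridecanoate F1, together with double-bond isomers that converge later. DIBAL-H at −78 °C should give (2S)-2-hydroxy-2-methyl-4-methylidene-13-[4-(tert-butyldimethylsilyloxy)phenyl]tridecanal F2. Ketenylidenetriphenylphosphorane (Ph3P=C=C=O, toluene, 90 °C; O-acylation, then intramolecular Wittig reaction) should give (5S)-5-methyl-5-{2-methylidene-11-[4-(tert-butyldimethylsilyloxy)phenyl]undecyl}furan-2(5H)-one F3. Mukaiyama–Isayama hydroperoxysilylation (Co(thd)2, O2, Et3SiH, 1,2-dichloroethane), in which the electron-rich isolated alkene reacts in preference to the butenolide, should give (5S)-5-methyl-5-{2-methyl-2-(triethylsilylperoxy)-11-[4-(tert-butyldimethylsilyloxy)phenyl]undecyl}furan-2(5H)-one F4 as both C6 epimers. HCl (cat.)/MeOH at 0 °C, then Et2NH in CF3CH2OH, frees the hydroperoxide, which closes the 1,2-dioxane by intramolecular oxa-Michael addition to the butenolide (cis fusion, C3 set by C4); 14 is separated from its C6 epimer.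

2. Step 5. What may go wrong: the hydroperoxide may add at the unsubstituted diene terminus (1,6) instead of C3, and reversible addition (retro-oxa-Michael) may erode the enantiomeric purity.
Fallback, setting out from 8 and returning at 12: the second double bond is kept masked during the conjugate addition. Benzeneselenol adds to 8 (CH2Cl2, 0 °C) to give 2-methyl-3-(phenylselanyl)propanal F5. Wittig reaction with 9 gives (2E)-4-methyl-5-(phenylselanyl)pent-2-enal F6, a γ-branched enal with a single electrophilic site. The same aminocatalysed addition of 7 should give (3S)-3-({2-methoxy-11-[4-(tert-butyldimethylsilyloxy)phenyl]undecan-2-yl}peroxy)-4-methyl-5-(phenylselanyl)pentanal F7. NaClO2/NaH2PO4/H2O2 in MeCN–H2O oxidizes the aldehyde to the acid and the selenide to the selenoxide, (3S)-3-({2-methoxy-11-[4-(tert-butyldimethylsilyloxy)phenyl]undecan-2-yl}peroxy)-4-methyl-5-(phenylseleninyl)pentanoic acid F8 (not isolated). Its syn-elimination at rt can only take the C4 hydrogen and unveils the isopropenyl group of 12.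

3. Step 3. What may go wrong: the primary ozonide may fragment toward the ketone and formaldehyde oxide, and ozone may slowly attack the silyloxy arene; both lower the amount of 7.
Fallback, ozone-free, setting out from 4 and returning at 7 (it also replaces step 2): (1-methoxyethenyl)lithium F9, made from methyl vinyl ether and t-BuLi (THF, −65 to 0 °C), is alkylated with 4 (THF/DMPU) to the enol ether tert-butyl[4-(10-methoxyundec-10-en-1-yl)phenoxy]dimethylsilane F10. Acid-catalysed Markovnikov addition of anhydrous ethereal H2O2 (PPTS cat., 0 °C) to the enol ether should then give 7 directly.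

Further compounds
F1 | step 7 | methyl (2S)-2-hydroxy-2-methyl-4-methylidene-13-[4-(tert-butyldimethylsilyloxy)phenyl]tridecanoate | C=C(CCCCCCCCCc1ccc(O[Si](C)(C)C(C)(C)C)cc1)C[C@](C)(O)C(=O)OC
F2 | step 7 | (2S)-2-hydroxy-2-methyl-4-methylidene-13-[4-(tert-butyldimethylsilyloxy)phenyl]tridecanal | C=C(CCCCCCCCCc1ccc(O[Si](C)(C)C(C)(C)C)cc1)C[C@](C)(O)C=O
F3 | step 7 | (5S)-5-methyl-5-{2-methylidene-11-[4-(tert-butyldimethylsilyloxy)phenyl]undecyl}furan-2(5H)-one | C=C(CCCCCCCCCc1ccc(O[Si](C)(C)C(C)(C)C)cc1)C[C@]1(C)OC(=O)C=C1
F4 | step 7 | (5S)-5-methyl-5-{2-methyl-2-(triethylsilylperoxy)-11-[4-(tert-butyldimethylsilyloxy)phenyl]undecyl}furan-2(5H)-one, both C6 epimers | CC[Si](CC)(CC)OOC(C)(CCCCCCCCCc1ccc(O[Si](C)(C)C(C)(C)C)cc1)C[C@]1(C)OC(=O)C=C1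
F5 | step 5 | 2-methyl-3-(phenylselanyl)propanal | CC(C[Se]c1ccccc1)C=O
F6 | step 5 | (2E)-4-methyl-5-(phenylselanyl)pent-2-enal | CC(C[Se]c1ccccc1)/C=C/C=O
F7 | step 5 | (3S)-3-({2-methoxy-11-[4-(tert-butyldimethylsilyloxy)phenyl]undecan-2-yl}peroxy)-4-methyl-5-(phenylselanyl)pentanal | CC(C[Se]c1ccccc1)[C@H](CC=O)OOC(C)(OC)CCCCCCCCCc1ccc(O[Si](C)(C)C(C)(C)C)cc1
F8 | step 5 | (3S)-3-({2-methoxy-11-[4-(tert-butyldimethylsilyloxy)phenyl]undecan-2-yl}peroxy)-4-methyl-5-(phenylseleninyl)pentanoic acid | CC(C[Se](=O)c1ccccc1)[C@H](CC(=O)O)OOC(C)(OC)CCCCCCCCCc1ccc(O[Si](C)(C)C(C)(C)C)cc1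
F9 | step 3 | (1-methoxyethenyl)lithium | [Li]C(=C)OC
F10 | step 3 | tert-butyl[4-(10-methoxyundec-10-en-1-yl)phenoxy]dimethylsilane | C=C(OC)CCCCCCCCCc1ccc(O[Si](C)(C)C(C)(C)C)cc1
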